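## Structural features

Numbering used throughout: C1 (angelate), C2 (isovalerate), C3 (free hydroxyl), C4 (CMe2), C5, C6, C7 (ketone), C8=C9 (methyl on C9), C10, C11 (quaternary, methyl). The target is a tricyclic sesquiterpenoid diester in which the cyclobutane C5–C6–C11–C10 is spanned on one face by the enone bridge C6–C7(=O)–C8=C9–C10 (a bicyclo[3.1.1]heptenone) and on the other face by the chain C5–C4–C3–C2–C1–C11, which closes the seven-membered ring. All seven stereocentres are contiguous: C1, C2 and C3 carry oxygen (O1 trans to O2, O2 cis to O3), C1 adjoins the quaternary C11, and C5, C6, C10 and C11 are the four cyclobutane carbons, locked by the two bridges. Fragile elements are the (Z)-2-methylbut-2-enoate (isomerises to the E ester under base, nucleophilic catalysts or heat), the cis C2/C3 hydroxy ester pair (acyl migration), the enone, and the strained cyclobutane, which at the tertiary-carbinol stage can undergo retro-aldol cleavage or cationic rearrangement. The real difficulties are the cyclobutane with its quaternary carbon C11 shared by all three rings, the differentiation of three neighbouring secondary oxygens, and the C1 configuration, because the two faces of C1 differ only through the remote C7 and C9 ends of the lower bridge. The key step exploits that C11 is alpha to the C1 carbonyl and 1,3 to C10 across ring B (C5–C6–C7–C8–C9–C10) of a cis-fused bicyclic precursor, while C9 must later lose an oxygen to become part of C8=C9: a C9–C10 epoxide supplies both the electrophile for C10–C11 and the leaving group for the enone.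

## Logic of the disconnections

23 to 22: the C2–O acyl bond is cut last, so that the cis hydroxy ester never meets acid or oxidant. The forward acylation must choose O2 over the neopentylic O3.

22 to 21: both C2–O and C3–O are cut as one syn addition to C2=C3. Two stereocentres come from one operation, and the forward step must add anti to the C1 acyloxy group and leave the two conjugated alkenes alone.

21 to 19 (through 20): water is added back across C8=C9 and C7 is masked as a dioxolane. This is the oxidation pattern the key step delivers; the forward step must unmask and eliminate without touching the angelate.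

19 to 18 to 17: the C1–O acyl bond, then the C1–H bond, are cut. This leads back to an enone whose C2=C3 bond has blocked enolisation towards C2; the reduction must be reagent-controlled because the substrate offers almost no facial bias at C1.

17 to 16: the C10–C11 bond is cut. This removes the cyclobutane, the quaternary centre and one ring, and leaves a cis-fused bicyclo[5.4.0]undecenone; the forward step needs anti opening at C10 by carbon.

16 to 15: the two C–O bonds of the oxirane are cut. The forward epoxidation must occur on the face of H5 and H6, anti to C11.

15 to 14: the C11–CH3 bond is cut. Earlier intermediates are freed of a stereocentre that is in any case erased in the dienolate, and 15 is left with exactly one acidic hydrogen.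

14 to 13: C2=C3 is cut by retro-metathesis, opening the seven-membered ring to two cis arms on ring B.

13 to 12 to 11: the C1–C2 bond (vinyl to acyl), then the amide, are cut back to a methyl ester.

11 to 10 to 8: the ketal with C9=C10 is traced to the conjugated C8=C9 enone, and that to the saturated ketone. A saturated C9–C10 unit would give no handle for the epoxide, so the alkene is generated by dehydrogenation and moved into place while C7 is protected. A dioxolane at C7 is preferred to a silyl ether because it adds no stereocentre and needs no late oxidation.

8 to 5 and 6: the C4–C5 bond and the C6–H bond are cut. Conjugate addition of 6 makes the quaternary C4 and, with kinetic protonation, the cis arms; C9 of 5 controls the face.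

5 to 4 to 1 and 2: C8–C9 (Michael), C5=C6 (aldol condensation) and the C8 ester (decarboxylation) are cut. A racemic cyclohexenone would give a racemic target, so the single stereocentre C9 is set by catalysis, relays its configuration to C5 and C6, and is then destroyed.

## Other disconnections considered

Alternative 1: The cut is C4–C5 plus C1–C11. In the forward step the tertiary alpha-keto radical is generated from 4-bromo-4-methylpent-1-yn-3-one A2 with fac-Ir(ppy)3 and Hantzsch ester and adds to the unsubstituted bridgehead C5 of the methyl-substituted bicyclo[1.1.0]butane A1. The resulting tertiary cyclobutyl radical at C11 closes 7-endo-dig on the alkyne terminus to give the tricyclic cycloheptenone A3.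
- In its favour: it is convergent, the bromo ynone A2 is a small and simple partner, it makes two C–C bonds, both quaternary carbons and the seven-membered ring in one operation, and strain release drives the first addition. On convergence and bonds formed per step it is better than the chosen plan.
- Against it: A1 is a strained, enantiopure tricyclic hydrocarbon derivative whose own synthesis is not obvious. The cyclobutyl radical can be reduced before the slow 7-endo closure. A3 carries the carbonyl at C3 and the alkene at C1=C2, so a syn dihydroxylation would make O1 and O2 cis, whereas the target has them trans; an inversion or an epoxide detour would be needed. C9 is still saturated and the enone must be introduced later.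
- Comparison: on step economy for the carbon skeleton it is the better plan. On stereochemical mapping of the triol and on certainty of mechanism (radical chain with competing reduction against a polar closure that has only one acidic site) the chosen plan is safer.

Alternative 2: The cut is the C8=C9 double bond, traced back to the bridged sulfone A4 (a 3-thiabicyclo[4.1.1]octane dioxide). In the forward step KOH and CCl4 halogenate an alpha-carbon, 1,3-elimination gives the episulfone, and loss of SO2 gives the tricyclic alkene A5.
- In its favour: the alkene position is unambiguous, since halogenation at either alpha-carbon leads to the same alkene. The strained bicyclo[3.1.1]heptene is made late from a less strained thia ring. A5 is an allylic ketal, so the enone appears on simple hydrolysis without a dehydration. On regiochemical certainty of the enone it is the equal or the better of the chosen plan.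
- Against it: the step forms no sigma bond of the skeleton and no stereocentre, so the cyclobutane and its quaternary carbon must already be present in A4 and have to be made some other way. Dichlorocarbene generated under these conditions can add to the new trisubstituted alkene.
- Comparison: mechanistically it is reliable, but the structural problem is only postponed and the overall step count should be higher than in the chosen plan, whose key step builds the cyclobutane itself.

Alternative 3: The cut is C7–C8, traced back to the bicyclo[2.1.1]hexanone A6 with a bromomethyl group on C9. In the forward step Bu3SnH generates the primary radical, which adds to the C7 carbonyl; the cyclopropyloxy radical opens by C7–C9 cleavage to the tertiary C9 radical, and hydrogen transfer gives the saturated ketone A7.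
- In its favour: bicyclo[2.1.1]hexanones are accessible by crossed intramolecular [2+2] photocycloaddition, which is a strong way to make a cyclobutane with quaternary carbons, and the C7 ketone arrives unprotected in its final position. On that last point it is better than the chosen plan.
- Against it: the rearranged radical is stabilised only as a tertiary alkyl radical, so direct reduction of the primary radical competes and slow addition of a toxic tin hydride is needed. The fully oxygenated seven-membered ring must survive photochemical and radical steps. The product is saturated at C8–C9, so a separate dehydrogenation is still required.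
- Comparison: structurally it addresses the bicyclo[3.1.1] unit but not the seven-membered ring or any stereocentre of the target. In step economy it is roughly equal at the ring-expansion stage and longer overall.

Key step: step 11

Remark on the chemistry: in step 12 the fully substituted C11 is assumed to act as the larger carbonyl substituent and the C2=C3 vinyl carbon as the smaller one.
Remark on the chemistry: the C11 configuration of 15 and 16 is drawn as expected for alkylation on the convex face; it is erased in the dienolate of step 11, so the epimer would serve equally.
Remark on the chemistry: the sense of induction in step 1 is assigned from the usual shielding model of diarylprolinol silyl ethers.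

Step 1
Reactants: 1 dimethyl 3-oxohexanedioate; 2 (E)-but-2-enal
Product: 4 methyl (6S)-3-(2-methoxy-2-oxoethyl)-6-methyl-2-oxocyclohex-3-ene-1-carboxylate (both epimers at the ester-bearing ring carbon), via Michael adduct 3 (not isolated)
Conditions: (R)-α,α-diphenylprolinol trimethylsilyl ether (10 mol%), toluene, 0 °C to rt; then p-TsOH·H2O (20 mol%), toluene, 80 °C
Reagents that add atoms: none
Why: Iminium activation of 2 lets the doubly activated carbon of 1 add to the enal face left open by the catalyst, which should set C9 as (S) (organocatalytic Michael addition). Acid then drives intramolecular aldol condensation of the C6 methylene onto the aldehyde, the only closure that gives a six-membered ring.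

Step 2
Reactants: 4
Product: 5 methyl 2-[(4S)-4-methyl-6-oxocyclohex-1-en-1-yl]acetate
Conditions: LiCl, H2O, DMSO, 140 °C
Reagents that add atoms: none
Why: Krapcho dealkoxycarbonylation should remove only the ester that is beta to the ketone; the side-chain ester is not activated and C9 has no acidic hydrogen.

Step 3
Reactants: 5; 6 trimethyl(3-methylbut-2-en-1-yl)silane
Product: 8 methyl 2-[(1S,2S,4S)-4-methyl-2-(2-methylbut-3-en-2-yl)-6-oxocyclohexyl]acetate, via trichlorotitanium enolate 7 (not isolated)
Conditions: TiCl4 (1.2 equiv), CH2Cl2, −78 °C; then CH3OH/aq. NH4Cl at −78 °C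
Reagents that add atoms: none
Why: Hosomi–Sakurai conjugate addition: the allylsilane attacks C5 through its disubstituted terminus, creating the quaternary C4, on the face anti to the C9 methyl (trans-3,5 addition to a 5-substituted cyclohexenone). Protonation of enolate 7 at C6 from the face opposite the new pseudoaxial C5 group should give the two arms cis.

Step 4
Reactants: 8
Product: 10 methyl 2-[(1S,6S)-4-methyl-6-(2-methylbut-3-en-2-yl)-2-oxocyclohex-3-en-1-yl]acetate, via silyl enol ether 9 (not isolated)
Conditions: LiN(i-Pr)2 (1.05 equiv), THF, −78 °C, then (CH3)3SiCl; Pd(OAc)2 (1.05 equiv), CH3CN, rt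
Reagents that add atoms: none
Why: Kinetic deprotonation should take the unhindered C8 methylene and not the tertiary C6–H, so C6 is not epimerised. Saegusa–Ito oxidation of 9 then gives the C8=C9 enone and removes the relay stereocentre C9.

Step 5
Reactants: 10
Product: 11 methyl 2-[(6S,7S)-9-methyl-7-(2-methylbut-3-en-2-yl)-1,4-dioxaspiro[4.5]dec-8-en-6-yl]acetate
Conditions: HOCH2CH2OH, p-TsOH·H2O (cat.), benzene, reflux, Dean–Stark
Reagents that add atoms: ethane-1,2-diol, OCCO
Why: Acid-catalysed ketalisation of a 3-methylcyclohex-2-enone passes through the linear dienol and traps the beta,gamma-isomer, the same deconjugative ketalisation that turns steroidal 4-en-3-ones into 5-ene ketals. It should place the ring alkene at C9=C10 and mask C7 without creating a stereocentre.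

Step 6
Reactants: 11
Product: 12 N-methoxy-N-methyl-2-[(6S,7S)-9-methyl-7-(2-methylbut-3-en-2-yl)-1,4-dioxaspiro[4.5]dec-8-en-6-yl]acetamide
Conditions: CH3NH(OCH3)·HCl, i-PrMgCl, THF, −20 °C
Reagents that add atoms: N,O-dimethylhydroxylamine hydrochloride, CNOC.Cl
Why: Aminolysis of the methyl ester by the magnesium amide should give the Weinreb amide directly; ketal and alkenes are inert.

Step 7
Reactants: 12
Product: 13 1-[(6S,7S)-9-methyl-7-(2-methylbut-3-en-2-yl)-1,4-dioxaspiro[4.5]dec-8-en-6-yl]but-3-en-2-one
Conditions: CH2=CHMgBr, THF, 0 °C; inverse quench into cold aq. citric acid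
Reagents that add atoms: vinylmagnesium bromide, C=C[Mg]Br
Why: The chelated tetrahedral adduct of a Weinreb amide stops at the ketone stage. The acidic inverse quench keeps the liberated amine from adding to the vinyl ketone.

Step 8
Reactants: 13
Product: 14 cis-fused 4,4,9-trimethyl-7,7-(ethylenedioxy)bicyclo[5.4.0]undeca-2,9-dien-1-one (target numbering; H5 and H6 cis)
Conditions: second-generation Hoveyda–Grubbs catalyst [RuCl2(H2IMes)(=CH-C6H4-2-O-i-Pr)] (10 mol%), toluene (0.005 M), 80 °C
Reagents that add atoms: none
Why: Ring-closing metathesis of the vinyl ketone with the vinyl group on C4 should close the seven-membered enone and form C2=C3, necessarily cis. The cis arms favour closure and the trisubstituted ring-B alkene does not take part.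

Step 9
Reactants: 14
Product: 15 the 11-methyl derivative of 14 (methyl cis to H6)
Conditions: LiN(i-Pr)2 (1.05 equiv), THF, −78 °C; CH3I, −78 to −40 °C
Reagents that add atoms: iodomethane, CI
Why: C4 is quaternary, so only C11 can be deprotonated; the cross-conjugated dienolate should be methylated on the convex face (ketone enolate alkylation).

Step 10
Reactants: 15
Product: 16 the 9,10-epoxide of 15 (oxygen cis to H5 and H6, anti to C11)
Conditions: m-CPBA (1.2 equiv), NaHCO3, CH2Cl2, 0 °C
Reagents that add atoms: 3-chloroperoxybenzoic acid, O=C(OO)c1cccc(Cl)c1
Why: Prilezhaev epoxidation selects the electron-rich trisubstituted C9=C10 alkene over the enone. Ring A and the quaternary C4 on allylic C5 shield the concave face, so oxygen should arrive on the face of H5 and H6.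

Step 11
Reactants: 16
Product: 17 tricyclic hydroxy ketal enone (C10–C11 bond formed; C1 ketone, C2=C3, C9 tertiary alcohol, C7 dioxolane)
Conditions: KOC(CH3)3 (1.5 equiv), (CH3)3COH/THF, 25 to 50 °C, dilute; then H2O
Reagents that add atoms: none
Why: KOC(CH3)3 removes the only acidic proton of 16 (C11–H; C4 is quaternary and C6–H is not activated) to give the cross-conjugated dienolate. In the ring-B conformer with C11 axial, C11 lies over C10 on the face opposite the epoxide oxygen and displaces the C10–O bond in an SN2 manner, a 4-exo-tet closure that forms C10–C11, the cyclobutane and the bicyclo[3.1.1]heptane unit. The closest known reaction types are the intramolecular ketone-enolate alkylation that closes the four-membered ring of pinane skeletons and the base-induced cyclisation of epoxy nitriles, where exo opening to a four-membered ring is preferred over endo opening to a five-membered ring. C10 is set by inversion (anti opening). The quaternary C11 is set by the tether: the cis ring fusion holds C11 on the face of C4, so C1 and C4 must end on the same face of the new cyclobutane. The step needs C- over O-alkylation, attack at secondary C10 and not tertiary C9, and backside approach: the enolate oxygen cannot reach the backside of C10 while ring A is intact, attack at C9 would be a 5-endo opening at a fully substituted carbon, and step 10 placed the epoxide anti to C11. The C9 alkoxide stays in place and is protonated on work-up.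

Step 12
Reactants: 17
Product: 18 the (1R)-allylic alcohol of 17 (hydroxyl on the C6 side)
Conditions: (S)-Me-CBS oxazaborolidine (0.3 equiv), catecholborane (2.5 equiv), toluene, −78 °C; then H2O
Reagents that add atoms: none
Why: Corey–Bakshi–Shibata 1,2-reduction: the two faces of C1 are almost equivalent in the substrate, so the catalyst should decide. With C11 as the large group the (S)-catalyst delivers hydride to the C10-side face.

Step 13
Reactants: 18
Product: 19 the C1 (Z)-2-methylbut-2-enoate of 18
Conditions: (Z)-2-methylbut-2-enoic acid, 2,4,6-trichlorobenzoyl chloride, Et3N, toluene, rt; then 18, 80 °C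
Reagents that add atoms: (Z)-2-methylbut-2-enoic acid, C/C=C(/C)C(=O)O
Why: Acylation by the preformed mixed anhydride without a nucleophilic catalyst (Yamaguchi-type esterification) is the usual way to make angelates of hindered alcohols without Z to E isomerisation. The tertiary C9 hydroxyl should not react.

Step 14
Reactants: 19
Product: 21 dienone angelate (C7 ketone, C8=C9, C2=C3), via hydroxy ketone 20 (not isolated)
Conditions: p-TsOH·H2O (0.3 equiv), THF/H2O (4:1), 50 °C
Reagents that add atoms: water, O
Why: Acidic hydrolysis frees the C7 ketone, and the tertiary beta-hydroxyl should then leave through the enol, as in the conversion of 5-hydroxy-3-ketal steroids into 4-en-3-ones. Elimination through the C7 enol can only give C8=C9.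

Step 15
Reactants: 21
Product: 22 the 2,3-diol of 21 (O2 and O3 cis, both trans to O1)
Conditions: OsO4 (5 mol%), N-methylmorpholine N-oxide (1.1 equiv), acetone/H2O, 0 °C to rt
Reagents that add atoms: osmium tetroxide, O=[Os](=O)(=O)=O; N-methylmorpholine N-oxide, C[N+]1([O-])CCOCC1; water, O
Why: Upjohn dihydroxylation: the isolated cis C2=C3 alkene is more electron-rich than the two conjugated trisubstituted alkenes. The reagent should add anti to the C1 acyloxy group.

Step 16
Reactants: 22
Product: 23 CNP0251293.1 (target)
Conditions: 3-methylbutanoyl chloride (1.1 equiv), pyridine, CH2Cl2, −20 to 0 °C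
Reagents that add atoms: 3-methylbutanoyl chloride, CC(C)CC(=O)Cl
Why: The C3 hydroxyl is neopentylic (next to C4), so acylation should occur at O2. No acyl-transfer catalyst or strong base is used, which limits migration to O3 and isomerisation of the angelate.

## Compound list

1 | dimethyl 3-oxohexanedioate | COC(=O)CC(=O)CCC(=O)OC | starting material
2 | (E)-but-2-enal | C/C=C/C=O | starting material
3 | dimethyl 3-oxo-2-[(2S)-4-oxobutan-2-yl]hexanedioate (epimers at C2 of the diester) | COC(=O)CCC(=O)C(C(=O)OC)[C@@H](C)CC=O | intermediate
4 | methyl (6S)-3-(2-methoxy-2-oxoethyl)-6-methyl-2-oxocyclohex-3-ene-1-carboxylate (epimers at the ester-bearing ring carbon) | COC(=O)CC1=CC[C@H](C)C(C(=O)OC)C1=O | intermediate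
5 | methyl 2-[(4S)-4-methyl-6-oxocyclohex-1-en-1-yl]acetate | COC(=O)CC1=CC[C@H](C)CC1=O | intermediate
6 | trimethyl(3-methylbut-2-en-1-yl)silane | CC(C)=CC[Si](C)(C)C | starting material
7 | trichlorotitanium enolate (C6=C7) of 8 | C=CC(C)(C)[C@@H]1C(CC(=O)OC)=C(O[Ti](Cl)(Cl)Cl)C[C@@H](C)C1 | intermediate
8 | methyl 2-[(1S,2S,4S)-4-methyl-2-(2-methylbut-3-en-2-yl)-6-oxocyclohexyl]acetate | C=CC(C)(C)[C@@H]1[C@@H](C(=O)C[C@@H](C)C1)CC(=O)OC | intermediate
9 | C7=C8 trimethylsilyl enol ether of 8 | C=CC(C)(C)[C@@H]1[C@@H](C(O[Si](C)(C)C)=C[C@@H](C)C1)CC(=O)OC | intermediate
10 | methyl 2-[(1S,6S)-4-methyl-6-(2-methylbut-3-en-2-yl)-2-oxocyclohex-3-en-1-yl]acetate | C=CC(C)(C)[C@@H]1[C@@H](C(=O)C=C(C)C1)CC(=O)OC | intermediate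
11 | methyl 2-[(6S,7S)-9-methyl-7-(2-methylbut-3-en-2-yl)-1,4-dioxaspiro[4.5]dec-8-en-6-yl]acetate | C=CC(C)(C)[C@@H]1[C@@H](C2(OCCO2)CC(C)=C1)CC(=O)OC | intermediate
12 | N-methoxy-N-methyl-2-[(6S,7S)-9-methyl-7-(2-methylbut-3-en-2-yl)-1,4-dioxaspiro[4.5]dec-8-en-6-yl]acetamide | C=CC(C)(C)[C@@H]1[C@@H](C2(OCCO2)CC(C)=C1)CC(=O)N(C)OC | intermediate
13 | 1-[(6S,7S)-9-methyl-7-(2-methylbut-3-en-2-yl)-1,4-dioxaspiro[4.5]dec-8-en-6-yl]but-3-en-2-one | C=CC(C)(C)[C@@H]1[C@@H](C2(OCCO2)CC(C)=C1)CC(=O)C=C | intermediate
14 | cis-fused 4,4,9-trimethyl-7,7-(ethylenedioxy)bicyclo[5.4.0]undeca-2,9-dien-1-one (target numbering) | O=C1C=CC(C)(C)[C@@H]2[C@@H](C3(OCCO3)CC(C)=C2)C1 | intermediate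
15 | 11-methyl derivative of 14 (methyl cis to H6) | O=C1C=CC(C)(C)[C@@H]2[C@@H](C3(OCCO3)CC(C)=C2)[C@@H]1C | intermediate
16 | 9,10-epoxide of 15 (oxygen cis to H5 and H6); key-step precursor | O=C1C=CC(C)(C)[C@@H]2[C@@H](C3(OCCO3)C[C@@]3(C)O[C@@H]23)[C@@H]1C | intermediate
17 | tricyclic enone with C9 tertiary alcohol and C7 dioxolane; key-step product | O=C1C=CC(C)(C)[C@@H]2[C@H]3C4(OCCO4)C[C@@](C)(O)[C@@H]2[C@@]13C | intermediate
18 | (1R)-allylic alcohol from 17 | O[C@@H]1C=CC(C)(C)[C@@H]2[C@H]3C4(OCCO4)C[C@@](C)(O)[C@@H]2[C@@]13C | intermediate
19 | C1 angelate of 18 | C/C=C(/C)C(=O)O[C@@H]1C=CC(C)(C)[C@@H]2[C@H]3C4(OCCO4)C[C@@](C)(O)[C@@H]2[C@@]13C | intermediate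
20 | C7 ketone with C9 tertiary alcohol (beta-hydroxy ketone) | C/C=C(/C)C(=O)O[C@@H]1C=CC(C)(C)[C@@H]2[C@H]3C(=O)C[C@@](C)(O)[C@@H]2[C@@]13C | intermediate
21 | dienone angelate (C7=O, C8=C9, C2=C3) | C/C=C(/C)C(=O)O[C@@H]1C=CC(C)(C)[C@@H]2[C@H]3C(=O)C=C(C)[C@@H]2[C@@]13C | intermediate
22 | 2,3-diol of 21 | C/C=C(/C)C(=O)O[C@@H]1[C@@H](O)[C@@H](O)C(C)(C)[C@@H]2[C@H]3C(=O)C=C(C)[C@@H]2[C@@]13C | intermediate
23 | CNP0251293.1 | C/C=C(/C)C(=O)O[C@@H]1[C@@H](OC(=O)CC(C)C)[C@@H](O)C(C)(C)[C@@H]2[C@H]3C(=O)C=C(C)[C@@H]2[C@@]13C | target

## Step count and least certain steps

Total step count: 16. Longest linear sequence: 16 steps (1 to 23); the route is linear, with 2 and 6 entering in steps 1 and 3.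

Step 11 (key step). The ring closure may fail to compete: the conformer with axial C11 may be sparsely populated, and an alkoxide leaving from a rigid oxirane to form a strained ring is a poor leaving group. The dienolate could then add intermolecularly to another enone, or the epoxide could isomerise to an allylic alcohol. The fallback keeps the same bond but uses a sulfonate. It sets out from 15: OsO4/N-methylmorpholine N-oxide should add to the ring-B alkene on the same convex face to give the cis-9,10-diol F1. CH3SO2Cl/Et3N should sulfonylate only the secondary C10 hydroxyl to give the C10 methanesulfonate F2, whose cis tertiary alkoxide cannot close an epoxide. KOC(CH3)3 then effects the classical intramolecular enolate alkylation with inversion at C10, and the route is rejoined at 17.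

Step 3. The cis relationship of the two arms may be lost by unselective protonation of the enolate or by epimerisation at C6 while C7 is still a ketone; the hindered 2-substituted enone may also react sluggishly. The fallback separates bond formation from protonation. It sets out from 5 and 6: the addition is run as before, but Et3N is added before work-up so that the silyl group is transferred to oxygen and the regiodefined C6=C7 trimethylsilyl enol ether F3 is isolated. F3 is then cleaved with (C4H9)4NF in the presence of CH3CO2H at −78 °C, so that the enolate is protonated under kinetic control from the face opposite the C5 group, and the route is rejoined at 8.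

Step 5. Double-bond migration may be incomplete or go to the exocyclic position, C6 may epimerise through the cross-conjugated enol, and the ester may exchange with the diol. The fallback separates deconjugation from protection. It sets out from 10: pyrrolidine (benzene, reflux) should give the linear dienamine F4. Buffered hydrolysis (aq. CH3CO2H/CH3CO2Na, 0 °C) protonates at C8 and should give the beta,gamma-unsaturated ketone F5. F5 is then ketalised without equilibration using 1,2-bis(trimethylsilyloxy)ethane and catalytic (CH3)3SiOSO2CF3 at −78 °C, and the route is rejoined at 11.

Step 8. Catalyst turnover may be poor because one alkene is electron-poor and the other sits on a quaternary carbon, so oligomerisation by cross-metathesis can take over. The fallback changes the substrate class. It sets out from 13: NaBH4/CeCl3·7H2O should give the dienol F6, whose allylic hydroxyl makes the C1-side alkene a good site for catalyst loading. Ring-closing metathesis with the second-generation Grubbs catalyst [RuCl2(H2IMes)(PCy3)(=CHPh)] should give the cycloheptenol F7, and Dess–Martin oxidation rejoins the route at 14.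

Step 12. Facial selectivity may be poor or reversed if the catalyst does not rank C11 and the vinyl group as assumed; the substrate itself gives no help. The fallback replaces control by correction. It sets out from 17: NaBH4/CeCl3·7H2O should give 18 together with its C1 epimer F8, which are separated. 18 continues as planned, and F8 is esterified with (Z)-2-methylbut-2-enoic acid under Mitsunobu conditions (PPh3, diisopropyl azodicarboxylate), which inverts C1 and rejoins the route at 19.

Step 16. Regiocontrol of acylation may be incomplete (ester at O3, diester), or the acyl group may migrate across the cis diol. The fallback activates one oxygen selectively. It sets out from 22: (C4H9)2SnO (toluene, reflux, water removal) should give the dibutylstannylene acetal F9, which on treatment with 3-methylbutanoyl chloride at 0 °C is expected to acylate the less hindered O2, and the route is rejoined at 23.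

## Further compounds

F1 | step 11 | cis-9,10-diol of 15 (both hydroxyls cis to H5 and H6) | O=C1C=CC(C)(C)[C@@H]2[C@@H](C3(OCCO3)C[C@@](C)(O)[C@H]2O)[C@@H]1C
F2 | step 11 | C10 methanesulfonate of F1 | O=C1C=CC(C)(C)[C@@H]2[C@@H](C3(OCCO3)C[C@@](C)(O)[C@H]2OS(C)(=O)=O)[C@@H]1C
F3 | step 3 | C6=C7 trimethylsilyl enol ether of 8 | C=CC(C)(C)[C@@H]1C(CC(=O)OC)=C(O[Si](C)(C)C)C[C@@H](C)C1
F4 | step 5 | linear pyrrolidine dienamine of 10 | C=CC(C)(C)[C@@H]1[C@@H](C(N2CCCC2)=CC(C)=C1)CC(=O)OC
F5 | step 5 | beta,gamma-unsaturated ketone (C9=C10) isomer of 10 | C=CC(C)(C)[C@@H]1[C@@H](C(=O)CC(C)=C1)CC(=O)OC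
F6 | step 8 | dienol from 1,2-reduction of 13 (carbinol epimers) | C=CC(C)(C)[C@@H]1[C@@H](C2(OCCO2)CC(C)=C1)CC(O)C=C
F7 | step 8 | cycloheptenol corresponding to 14 (carbinol epimers) | OC1C=CC(C)(C)[C@@H]2[C@@H](C3(OCCO3)CC(C)=C2)C1
F8 | step 12 | C1 epimer of 18 | O[C@H]1C=CC(C)(C)[C@@H]2[C@H]3C4(OCCO4)C[C@@](C)(O)[C@@H]2[C@@]13C
F9 | step 16 | 2,3-O-dibutylstannylene acetal of 22 | C/C=C(/C)C(=O)O[C@@H]1[C@H]4O[Sn](CCCC)(CCCC)O[C@H]4C(C)(C)[C@@H]2[C@H]3C(=O)C=C(C)[C@@H]2[C@@]13C
A1 | alternative 1 | methyl-substituted bicyclo[1.1.0]butane bridged by the ketal-bearing C7–C8–C9 chain | C[C@@]12[C@H]3[C@@H]1[C@@H]2[C@@H](C)CC34OCCO4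
A2 | alternative 1 | 4-bromo-4-methylpent-1-yn-3-one | C#CC(=O)C(C)(C)Br
A3 | alternative 1 | tricyclic cycloheptenone (C3 ketone, C1=C2) with ketal-protected saturated C7–C9 bridge | C1=CC(=O)C(C)(C)[C@@H]2[C@H]3C4(OCCO4)C[C@H](C)[C@@H]2[C@@]13C
A4 | alternative 2 | bridged cyclic sulfone (sulfur between C8 and C9; either C9 epimer) | CC(C)(C)[Si](C)(C)O[C@@H]1[C@H]4OC(C)(C)O[C@H]4C(C)(C)[C@@H]2[C@H]3C5(OCCO5)CS(=O)(=O)[C@H](C)[C@@H]2[C@@]13C
A5 | alternative 2 | tricyclic alkene (C8=C9) with C7 ethylene ketal | CC(C)(C)[Si](C)(C)O[C@@H]1[C@H]4OC(C)(C)O[C@H]4C(C)(C)[C@@H]2[C@H]3C5(OCCO5)C=C(C)[C@@H]2[C@@]13C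
A6 | alternative 3 | bicyclo[2.1.1]hexanone with bromomethyl and methyl on C9 (either C9 epimer) | CC(C)(C)[Si](C)(C)O[C@@H]1[C@H]4OC(C)(C)O[C@H]4C(C)(C)[C@@H]2[C@H]3C(=O)[C@](C)(CBr)[C@@H]2[C@@]13C
A7 | alternative 3 | protected tricyclic saturated C7 ketone | CC(C)(C)[Si](C)(C)O[C@@H]1[C@H]4OC(C)(C)O[C@H]4C(C)(C)[C@@H]2[C@H]3C(=O)C[C@H](C)[C@@H]2[C@@]13C
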